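**Retrosynthetic overview**

1. The C7=C8 exocyclic alkene is made last: E1cB dehydration of an aldol adduct, which comes from the enolate of a 2-bromo-4-hydroxy-4-octenylcyclopentenone and methyl (Z)-7-oxohept-5-enoate.
2. Key step: the cyclopentenone is made by a catalyst-controlled enantioselective oxa-Piancatelli rearrangement of a 2,3,5-trisubstituted furfuryl alcohol. This breaks the furan aromaticity and sets the only stereocentre (C12), with bromine and the lower chain already in place.
3. The furfuryl alcohol comes from furan by α-lithiation/allylation with (Z)-oct-2-enyl bromide, α-bromination, then halogen dance and hydroxymethylation.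
4. The Z-enal comes from a Z-selective Wittig reaction of a C5 ester ylide with glyoxal mono-acetal, then mild acetal hydrolysis.
5. Ring order: the furan ring is bought; the cyclopentenone, the only ring of the target, is formed once, in the key step.

Assumption: all compounds marked starting material are bought, and because the sense of induction in step 5 cannot be predicted with certainty, the (R)-configured acid is written and its mirror image is used instead if it delivers the enantiomer of 11.

**Route**

Step 1
Reactants: 1 (Z)-oct-2-en-1-ol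
Product: 2 (Z)-1-bromooct-2-ene
Conditions: CBr4 (1.1 equiv), PPh3 (1.15 equiv), CH2Cl2, 0 °C, 1 h
Reagents that add atoms: carbon tetrabromide, BrC(Br)(Br)Br
Why: Appel bromination replaces the primary allylic hydroxyl by SN2 displacement of an oxyphosphonium leaving group under neutral conditions, so the Z alkene is kept and no allylic transposition occurs; no stereocentre is formed.

Step 2
Reactants: 3 furan; 2 (Z)-1-bromooct-2-ene
Product: 5 2-[(2Z)-oct-2-en-1-yl]furan, via 2-lithiofuran 4 (not isolated)
Conditions: furan (3 equiv), n-BuLi (1.05 equiv), THF, −78 → 0 °C, 1 h; then 2, −78 °C → rt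
Reagents that add atoms: none
Why: α-lithiation of furan next to the ring oxygen followed by SN2 alkylation of the aryllithium with the primary allylic bromide gives the 2-alkylfuran with the Z alkene intact; no stereocentre is formed.

Step 3
Reactants: 5 2-[(2Z)-oct-2-en-1-yl]furan
Product: 6 2-bromo-5-[(2Z)-oct-2-en-1-yl]furan
Conditions: NBS (1.0 equiv), DMF, −20 → 0 °C, dark; crude product filtered through basic alumina and used at once
Reagents that add atoms: N-bromosuccinimide, O=C1CCC(=O)N1Br
Why: electrophilic aromatic bromination takes place at the free α-position of the π-excessive 2-alkylfuran much faster than at the isolated disubstituted alkene, and cold, dark, polar conditions suppress radical allylic bromination; no stereocentre is formed.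

Step 4
Reactants: 6 2-bromo-5-[(2Z)-oct-2-en-1-yl]furan
Product: 9 {3-bromo-5-[(2Z)-oct-2-en-1-yl]furan-2-yl}methanol, via 2-bromo-3-lithio-5-octenylfuran 7 (not isolated), via 3-bromo-2-lithio-5-octenylfuran 8 (not isolated)
Conditions: LiN(iPr)2 (1.1 equiv), THF, −78 °C, 45 min; then HCHO (gas, from cracked paraformaldehyde), −78 → −20 °C; H2O
Reagents that add atoms: formaldehyde, C=O
Why: base-induced halogen dance, in which the amide removes the ring proton ortho to bromine (C3), intermolecular bromine–lithium exchange relays bromine to C3 and lithium to the more stabilising α-position C2 (flanked by oxygen and bromine), and the resulting aryllithium adds to formaldehyde, while the hindered base at −78 °C does not deprotonate the furfurylic/allylic CH2 at a competitive rate; no stereocentre is formed.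

Step 5
Reactants: 9 {3-bromo-5-[(2Z)-oct-2-en-1-yl]furan-2-yl}methanol
Product: 11 (4S)-2-bromo-4-hydroxy-4-[(2Z)-oct-2-en-1-yl]cyclopent-2-en-1-one, via ring-opened hydroxydienone 10 (not isolated)
Conditions: (R)-3,3'-bis(2,4,6-triisopropylphenyl)-1,1'-binaphthyl-2,2'-diyl N-triflylphosphoramide, (ArO)2P(=O)NHSO2CF3 (10 mol%), H2O (5 equiv), CHCl3 (0.02 M), 0 → 30 °C
Reagents that add atoms: water, O
Why: Proposed new method: enantioselective oxa-Piancatelli rearrangement in which the strong chiral Brønsted acid ionises the primary furfuryl alcohol to a furfuryl cation (stabilised by the ring oxygen and the C5 alkyl group), water adds at the alkyl-bearing C5, the hemiketal opens to hydroxydienone 10, and its O-protonated form, a 1,4-dihydroxypentadienyl cation held by two hydrogen bonds to the chiral phosphoramidate anion, closes by conrotatory 4π electrocyclisation between the CH2 terminus and the carbinol carbon, the anion selecting one sense of conrotation and so fixing the only stereocentre (S descriptor here, the 12R centre of the target); the closest known reaction types are the oxa-Piancatelli rearrangement of 5-substituted primary furfuryl alcohols to 4-hydroxy-4-alkylcyclopentenones in hot water and the chiral phosphoric acid-catalysed aza-Piancatelli and Nazarov cyclisations.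

Step 6
Reactants: 12 methyl 5-bromopentanoate
Product: 13 (5-methoxy-5-oxopentyl)triphenylphosphonium bromide
Conditions: PPh3 (1.05 equiv), MeCN, reflux, 36 h; precipitate from Et2O
Reagents that add atoms: triphenylphosphine, c1ccc(cc1)P(c1ccccc1)c1ccccc1
Why: SN2 quaternisation of triphenylphosphine by the primary bromide gives the phosphonium salt with the ester untouched; no stereocentre is formed.

Step 7
Reactants: 13 (5-methoxy-5-oxopentyl)triphenylphosphonium bromide; 14 2,2-dimethoxyacetaldehyde (anhydrous, dried from the commercial aqueous solution)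
Product: 16 methyl (5Z)-7,7-dimethoxyhept-5-enoate, via phosphorus ylide 15 (not isolated)
Conditions: NaN(SiMe3)2 (1.0 equiv), THF, −78 °C, 30 min; then 14, −78 → 0 °C
Reagents that add atoms: none
Why: salt-free Wittig olefination of a non-stabilised ylide with an α-alkoxy aldehyde at low temperature goes through the kinetically favoured cis-oxaphosphetane and gives the Z alkene (typically ≥95:5); no stereocentre is formed.

Step 8
Reactants: 16 methyl (5Z)-7,7-dimethoxyhept-5-enoate
Product: 17 methyl (5Z)-7-oxohept-5-enoate
Conditions: 10% aq. oxalic acid on SiO2, CH2Cl2, 20 °C, 1 h; filtered, concentrated cold and used at once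
Reagents that add atoms: water, O
Why: mild acid-catalysed acetal hydrolysis on wet silica releases the Z-enal without isomerising it to the E-enal; no stereocentre is formed.

Step 9
Reactants: 11 (4S)-2-bromo-4-hydroxy-4-[(2Z)-oct-2-en-1-yl]cyclopent-2-en-1-one; 17 methyl (5Z)-7-oxohept-5-enoate
Product: 19 methyl (5Z)-7-[(2S)-4-bromo-2-hydroxy-2-[(2Z)-oct-2-en-1-yl]-5-oxocyclopent-3-en-1-yl]-7-hydroxyhept-5-enoate, via dilithium alkoxide enolate 18 (not isolated)
Conditions: LiN(SiMe3)2 (2.2 equiv), THF, −78 °C, 45 min; then 17 (1.2 equiv), −78 °C, 20 min; AcOH, −78 °C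
Reagents that add atoms: none
Why: directed aldol addition in which the tertiary alcohol is deprotonated first, the second equivalent of base forms the kinetic lithium enolate at the only enolisable position (the ring CH2), and this adds 1,2 to the enal at −78 °C, the alkoxide being no leaving group so that the enolate does not β-eliminate; the two new stereocentres form as a mixture and are both removed in step 10, while the tertiary carbinol centre is untouched.

Step 10
Reactants: 19 methyl (5Z)-7-[(2S)-4-bromo-2-hydroxy-2-[(2Z)-oct-2-en-1-yl]-5-oxocyclopent-3-en-1-yl]-7-hydroxyhept-5-enoate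
Product: 21 methyl (5Z,7E)-7-[(2R)-4-bromo-2-hydroxy-2-[(2Z)-oct-2-en-1-yl]-5-oxocyclopent-3-en-1-ylidene]hept-5-enoate, via allylic mesylate 20 (not isolated)
Conditions: MsCl (1.3 equiv), Et3N (4 equiv), CH2Cl2, −40 → 0 °C; chromatography removes the minor 7Z isomer
Reagents that add atoms: none
Why: selective mesylation of the secondary allylic alcohol (the hindered tertiary alcohol does not react) and E1cB elimination through the enolate give the exocyclic enone mainly as the E isomer (side chain anti to the ring carbonyl, the preferred geometry of 2-alkylidenecyclopentenones), the 5Z and 14Z alkenes and the carbinol centre are not touched, and the descriptor changes from S to R only because the new exocyclic alkene raises the CIP rank of the neighbouring ring carbon.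

**Compound list**

1 | (Z)-oct-2-en-1-ol | CCCCC/C=C\CO | starting material
2 | (Z)-1-bromooct-2-ene | CCCCC/C=C\CBr | intermediate
3 | furan | c1ccoc1 | starting material
4 | 2-lithiofuran | [Li]c1ccco1 | intermediate
5 | 2-[(2Z)-oct-2-en-1-yl]furan | CCCCC/C=C\Cc1ccco1 | intermediate
6 | 2-bromo-5-[(2Z)-oct-2-en-1-yl]furan | CCCCC/C=C\Cc1ccc(Br)o1 | intermediate
7 | 2-bromo-3-lithio-5-[(2Z)-oct-2-en-1-yl]furan | CCCCC/C=C\Cc1cc([Li])c(Br)o1 | intermediate
8 | 3-bromo-2-lithio-5-[(2Z)-oct-2-en-1-yl]furan | CCCCC/C=C\Cc1cc(Br)c([Li])o1 | intermediate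
9 | {3-bromo-5-[(2Z)-oct-2-en-1-yl]furan-2-yl}methanol | CCCCC/C=C\Cc1cc(Br)c(CO)o1 | intermediate
10 | (3E,7Z)-3-bromo-2-hydroxytrideca-1,3,7-trien-5-one (ring-opened hydroxydienone; the two carbon termini are cis across the C3=C4 bond) | C=C(O)/C(Br)=C\C(=O)C/C=C\CCCCC | intermediate
11 | (4S)-2-bromo-4-hydroxy-4-[(2Z)-oct-2-en-1-yl]cyclopent-2-en-1-one | CCCCC/C=C\C[C@@]1(O)C=C(Br)C(=O)C1 | intermediate
12 | methyl 5-bromopentanoate | COC(=O)CCCCBr | starting material
13 | (5-methoxy-5-oxopentyl)triphenylphosphonium bromide | COC(=O)CCCC[P+](c1ccccc1)(c1ccccc1)c1ccccc1.[Br-] | intermediate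
14 | 2,2-dimethoxyacetaldehyde | COC(OC)C=O | starting material
15 | methyl 5-(triphenyl-λ5-phosphanylidene)pentanoate (ylide) | COC(=O)CCCC=P(c1ccccc1)(c1ccccc1)c1ccccc1 | intermediate
16 | methyl (5Z)-7,7-dimethoxyhept-5-enoate | COC(=O)CCC/C=C\C(OC)OC | intermediate
17 | methyl (5Z)-7-oxohept-5-enoate | COC(=O)CCC/C=C\C=O | intermediate
18 | dilithium alkoxide enolate of 11 (lithium on the tertiary oxygen and on the enolate oxygen) | CCCCC/C=C\C[C@@]1(O[Li])C=C(Br)C(O[Li])=C1 | intermediate
19 | methyl (5Z)-7-[(2S)-4-bromo-2-hydroxy-2-[(2Z)-oct-2-en-1-yl]-5-oxocyclopent-3-en-1-yl]-7-hydroxyhept-5-enoate (mixture at the two new centres) | CCCCC/C=C\C[C@@]1(O)C=C(Br)C(=O)C1C(O)/C=C\CCCC(=O)OC | intermediate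
20 | methyl (5Z)-7-[(2S)-4-bromo-2-hydroxy-2-[(2Z)-oct-2-en-1-yl]-5-oxocyclopent-3-en-1-yl]-7-[(methylsulfonyl)oxy]hept-5-enoate | CCCCC/C=C\C[C@@]1(O)C=C(Br)C(=O)C1C(OS(C)(=O)=O)/C=C\CCCC(=O)OC | intermediate
21 | methyl (5Z,7E)-7-[(2R)-4-bromo-2-hydroxy-2-[(2Z)-oct-2-en-1-yl]-5-oxocyclopent-3-en-1-ylidene]hept-5-enoate (bromovulone I) | CCCCC/C=C\C[C@@]1(O)C=C(Br)C(=O)/C1=C/C=C\CCCC(=O)OC | target

**Step count and risks**

Total step count: 10. Longest linear sequence: 7 (steps 1, 2, 3, 4, 5, 9, 10); the aldehyde branch (steps 6–8) joins at step 9.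

Steps most likely to fail:

Step 5 (enantioselective rearrangement of a primary, bromine-bearing furfuryl alcohol). Ionisation may be slow, the cation may oligomerise, or the enantioselectivity may be low. The fallback sets out from 9 and comes back at 11. Compound 9 is rearranged without chiral control under conditions established for 5-alkylfurfuryl alcohols (ZnCl2, dioxane–water 1:1, 90 °C, or water–tert-butanol at 140 °C with microwave heating). This gives racemic 2-bromo-4-hydroxy-4-[(2Z)-oct-2-en-1-yl]cyclopent-2-en-1-one F1. The enantiomers are then separated by preparative chromatography on an amylose tris(3,5-dimethylphenylcarbamate) phase, and the S enantiomer is 11. The stereocentre then comes from resolution, not from catalysis.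

Step 4 (halogen dance next to a furfurylic/allylic CH2). Lateral deprotonation, an incomplete bromine shift or decomposition of the labile bromofuran 6 would ruin it. The fallback sets out from 5 and comes back at 11, introducing bromine only after the ring has been formed.
- Compound 5 is ring-lithiated with n-BuLi (THF, −78 → 0 °C) and trapped with formaldehyde to give {5-[(2Z)-oct-2-en-1-yl]furan-2-yl}methanol F2.
- The rearrangement of step 5 converts it into (4S)-4-hydroxy-4-[(2Z)-oct-2-en-1-yl]cyclopent-2-en-1-one F3.
- Nucleophilic epoxidation of the enone (t-BuOOH, DBU, CH2Cl2, 0 °C; the isolated alkene is inert to this oxidant) gives (2S)-2-hydroxy-2-[(2Z)-oct-2-en-1-yl]-6-oxabicyclo[3.1.0]hexan-4-one F4.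
- HBr (48% aq., THF, 0 °C) opens the epoxide at the carbon α to the ketone to give the bromohydrin (4S)-2-bromo-3,4-dihydroxy-4-[(2Z)-oct-2-en-1-yl]cyclopentan-1-one F5, which loses water by β-elimination to give 11.

Step 9 (dianion aldol with a Z-enal that isomerises easily). The enal may isomerise to E, enolise or add in a conjugate sense. The fallback sets out from 11 and 14 and comes back at 21, forming the 5Z alkene last.
- The dianion of 11 is condensed with the non-enolisable, geometrically inert aldehyde 14 to give the aldol adduct (4S)-2-bromo-4-hydroxy-5-(1-hydroxy-2,2-dimethoxyethyl)-4-[(2Z)-oct-2-en-1-yl]cyclopent-2-en-1-one F6.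
- MsCl and Et3N convert it through 1-[(2S)-4-bromo-2-hydroxy-2-[(2Z)-oct-2-en-1-yl]-5-oxocyclopent-3-en-1-yl]-2,2-dimethoxyethyl methanesulfonate F7 into (4R,5E)-2-bromo-5-(2,2-dimethoxyethylidene)-4-hydroxy-4-[(2Z)-oct-2-en-1-yl]cyclopent-2-en-1-one F8.
- Aqueous oxalic acid on silica unmasks (2E)-2-[(2R)-4-bromo-2-hydroxy-2-[(2Z)-oct-2-en-1-yl]-5-oxocyclopent-3-en-1-ylidene]acetaldehyde F9.
- After deprotonation of the tertiary alcohol with one equivalent of NaN(SiMe3)2, a Z-selective Wittig reaction with ylide 15 at −78 °C gives 21 directly.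

**Further compounds**

F1 | step 5 | racemic 2-bromo-4-hydroxy-4-[(2Z)-oct-2-en-1-yl]cyclopent-2-en-1-one | CCCCC/C=C\CC1(O)C=C(Br)C(=O)C1
F2 | step 4 | {5-[(2Z)-oct-2-en-1-yl]furan-2-yl}methanol | CCCCC/C=C\Cc1ccc(CO)o1
F3 | step 4 | (4S)-4-hydroxy-4-[(2Z)-oct-2-en-1-yl]cyclopent-2-en-1-one | CCCCC/C=C\C[C@@]1(O)C=CC(=O)C1
F4 | step 4 | (2S)-2-hydroxy-2-[(2Z)-oct-2-en-1-yl]-6-oxabicyclo[3.1.0]hexan-4-one (epoxide carbons as a mixture) | CCCCC/C=C\C[C@@]1(O)C2OC2C(=O)C1
F5 | step 4 | (4S)-2-bromo-3,4-dihydroxy-4-[(2Z)-oct-2-en-1-yl]cyclopentan-1-one | CCCCC/C=C\C[C@@]1(O)C(O)C(Br)C(=O)C1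
F6 | step 9 | (4S)-2-bromo-4-hydroxy-5-(1-hydroxy-2,2-dimethoxyethyl)-4-[(2Z)-oct-2-en-1-yl]cyclopent-2-en-1-one | CCCCC/C=C\C[C@@]1(O)C=C(Br)C(=O)C1C(O)C(OC)OC
F7 | step 9 | 1-[(2S)-4-bromo-2-hydroxy-2-[(2Z)-oct-2-en-1-yl]-5-oxocyclopent-3-en-1-yl]-2,2-dimethoxyethyl methanesulfonate | CCCCC/C=C\C[C@@]1(O)C=C(Br)C(=O)C1C(OS(C)(=O)=O)C(OC)OC
F8 | step 9 | (4R,5E)-2-bromo-5-(2,2-dimethoxyethylidene)-4-hydroxy-4-[(2Z)-oct-2-en-1-yl]cyclopent-2-en-1-one | CCCCC/C=C\C[C@@]1(O)C=C(Br)C(=O)/C1=C/C(OC)OC
F9 | step 9 | (2E)-2-[(2R)-4-bromo-2-hydroxy-2-[(2Z)-oct-2-en-1-yl]-5-oxocyclopent-3-en-1-ylidene]acetaldehyde | CCCCC/C=C\C[C@@]1(O)C=C(Br)C(=O)/C1=C/C=O
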